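The pitfall here is to take the first step as the slow one and give Q that step's half-life.

    Q ⇌ J + G (K1 = 0.078 M, k1 = 1.75 × 10⁻⁴ /s)
    Q + J → E (k2 = 0.0172 /M/s)
    D ⇌ J, rate k3*(cs3 - [J]) while solid is left; crystals form when [J] > cs3 (cs3 = 0.091 M, k3 = 0.0288 /s)
    G → Z (k4 = 1.11 × 10⁻⁴ /s)

| setting | teal | grey | amber |
|---|---|---|---|
| Q | 0.10 M | 0.10 M | 0.10 M |
| time | 80 min | 160 min | 320 min |

- in percentages every species weighs as the Q in it: one E counts as two
- for J the D are counted in
- as a solid, counted per litre of solution: D
- run time (teal): 80 min

1. which of these there is most of at the end, counted by the Q in it, teal (Q / E / J)
2. which of these there is most of at the end, counted by the Q in it, grey (Q / E / J)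
3. which of these there is most of at the end, counted by the Q in it, amber (Q / E / J)
4. how much there is at the end of the one of these that leads, in percent of the Q charged: teal
5. how much there is at the end of the one of these that leads, in percent of the Q charged: grey
6. how much there is at the end of the one of these that leads, in percent of the Q charged: amber

Two views stand against each other. The first says that the first step is slow and the second follows at once, so Q passes to E as one first-order step, with a half-life of 66 min (forward rate only). That puts E at 56.8 % in teal, 81.4 % in grey and 96.5 % in amber, and leaves 43.2 % of Q in teal.

The second view asks what [J] does. The first step makes J in proportion to [Q], and the second step removes J in proportion to [Q] times [J]. Since [Q] stands in both, they balance at one concentration whatever [Q] is: the holding level, the first step's forward constant over the second step's constant, 0.0102 M. This is a steady state for J, and I leave out the way back and the loss of G. In teal, J approaches the level with a half-life of 6.7 min, much shorter than Q's 66 min, so [J] can stay there while Q falls. At that level the second step takes Q as fast as the first, so Q is lost by a pseudo-first-order law at twice the forward constant, with a half-life of 33.0 min. The level is far below the solubility, so I expect no D.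

While [J] climbs, Q is spared part of that loss. The climb adds about the level's share of the charge, 10.2 %, to the exponent. I therefore take the fraction of Q left as the exponential of that share minus the doubled constant times the time, and E as what remains after Q and J at the level. This gives E leading, at 69.2 % in teal, 86.0 % in grey and 89.7 % in amber.

The forecast takes the second side with its own numbers, not mine: E, E and E leading at 68 %, 85 % and 92 %, on the ground that “J is eaten by Q almost as fast as it forms”.

The flasks give E in the lead at 67.9 % in teal, 85.8 % in grey and 92.3 % in amber. In teal, dissolved J is made 1.12 times as fast as it is used up at 25.0 min, and that ratio reads 0.943 at 80.0 min. Teal's J reads 9.10 % at the end, against the level's 10.2 %, and its Q reads 23.0 %. The first view keeps the opening of teal, about 6.7 min, while [J] is still climbing from nothing.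

In the neighbour that is teal stopped at 30 min, the same reckoning gives Q at 59.0 % and E at 30.9 %. The computed flask holds Q at 60 % and E at 31.2 %.

(Its constants are those of an exercise, and the outcome is calculated.)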